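Count turnovers on any repeat of these flasks, at every reading.

in all of them: free monomer 0.050 M
- winter: transfer agent 0.015 M; initiator 2.3 mol%; impurity 3.2 mM; run made earlier
- noon: transfer agent 0.015 M; initiator 3.9 mol%; impurity 3.2 mM; run made earlier
- autumn: transfer agent 0.015 M; initiator 5.3 mol%; impurity 3.2 mM; run made earlier
- midnight: transfer agent 0.015 M; initiator 5.2 mol%; impurity 2.4 mM; run made earlier
- theta: transfer agent 0.0150 M; initiator 2.5 mol%; impurity 2.0 mM; time 8.0 min
- epsilon: transfer agent 0.0150 M; initiator 5.2 mol%; impurity 3.2 mM; time 4.0 min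

| run | time / min | monomer in chains / % | free monomer / % |
|---|---|---|---|
| winter | 0.833 | 2.3 | 96.9 |
| winter | 1.50 | 3.9 | 96.4 |
| winter | 2.50 | 5.8 | 94.2 |
| winter | 3.00 | 6.1 | 94.1 |
| winter | 4.00 | 7.0 | 92.4 |
| noon | 0.333 | 1.6 | 98.5 |
| noon | 1.00 | 4.2 | 94.9 |
| noon | 2.00 | 7.7 | 91.5 |
| noon | 3.00 | 10.0 | 88.7 |
| noon | 4.00 | 13.7 | 85.7 |
| autumn | 0.333 | 2.4 | 96.7 |
| autumn | 0.667 | 5.1 | 94.9 |
| autumn | 1.00 | 6.3 | 93.4 |
| autumn | 2.00 | 10.9 | 88.3 |
| autumn | 4.00 | 18.1 | 81.2 |
| midnight | 0.333 | 4.1 | 96.7 |
| midnight | 0.667 | 5.4 | 94.2 |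
| midnight | 1.00 | 7.9 | 91.6 |
| midnight | 2.00 | 13.3 | 86.4 |
| midnight | 4.00 | 21.5 | 78.8 |

(scatter of a reading: 0.5 percentage points)

1. the winner by amount of monomer in chains, in percent of the free monomer charged; "neither" if no more than 2 percentage points parts them (theta / epsilon / neither)
2. how much monomer in chains is there at the end, in percent of the free monomer charged: theta
3. how much monomer in chains is there at the end, in percent of the free monomer charged: epsilon



I pooled noon and autumn, the two runs with 3.2 mM of impurity that were read at both 2.00 min and 4.00 min, into a turnover count, the monomer in chains per initiator charged. It stood at 2.02 after 2.00 min and 3.46 after 4.00 min.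

I began with the main step, at the steady early pace:

pace = 1.01 /min
theta: 20.2 %; epsilon: 21.0 %

Then I added the fading. In those runs the second interval gave 0.710 of the first, and I let that ratio repeat for theta's later minutes:

count at 8.0 min = 5.20
theta: 13.0 %; epsilon: 18.0 %

Last came the impurity. Midnight, with 2.4 mM of it against 3.2 mM, read 4.13 turnovers, a ratio of 1.20 to the pooled count. I assumed that the share of initiator kept goes as a half-point over half-point plus impurity. This single reading, with its scatter, puts the half-point near 1.68 mM. Epsilon carries the impurity of the pooled runs and stays put, while theta gains: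

gain = 1.33
theta: 17.2 %; epsilon: 18.0 %

My gap of 0.80 percentage points is less than the margin of 2 points, so I called it neither.

The forecast differed, with 15.5 % for theta, 17.8 % for epsilon and the verdict “Epsilon probably wins, narrowly.”

The flasks gave 17.7 % for theta and 18.4 % for epsilon, so the call is neither.

    living end + transfer agent → dead chain (kL = 0.100 /M/s)
    free monomer + living end → monomer in chains + living end, rate k2*[living end]*[free monomer] (k = 0.900 /M/s)
    free monomer + initiator → living end + monomer in chains (k = 1.50 /M/s)
    initiator + impurity → spent initiator (k = 49.0 /M/s)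

Theta ended at 7.09 turnovers and epsilon at 3.53. The neighbour, epsilon with 21 mol% of initiator, reached 3.63 at 4.00 min. Neither asked flask had come to rest: initiator stood at 0 % in theta and 0 % in epsilon, but living end stood at 2.97 × 10⁻⁴ M and 7.24 × 10⁻⁴ M, with free monomer at 82.3 % and 81.6 %. Ten times the time takes theta to 31.5 % at 80.0 min, or 12.6 turnovers. Epsilon reaches 47.0 % at 40.0 min, or 9.05 turnovers, and the gap widens to 16 points.

The data are calculated on assumed constants; the scatter is artificial.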